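**Retrosynthetic overview**
1. Target 8 ⇒ O1–C2 bond: site- and enantioselective 6-endo oxa-Michael closure (chalcone-isomerase type) of the open-chain prenylated chalcone 6; this is the last step and sets C2 (S).
2. Chalcone 6 ⇒ Cα=Cβ bond: protecting-group-free Claisen–Schmidt condensation of prenylated acetophenone 3 with 4-hydroxybenzaldehyde 4.
3. Acetophenone 3 ⇒ aryl–prenyl bond: C-prenylation (prenyltransferase-like) of the symmetric 2′,6′-dihydroxy-4′-methoxyacetophenone 1 with prenyl bromide 2.
4. Ring order: rings A and B are bought; the heterocyclic C ring is formed last, so nothing follows the stereocentre-setting step.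

Assumption: 1 is bought as a catalogue compound (otherwise it is one selective 4-O-methylation away from phloroacetophenone).

**Step 1**
Reactants: 1 2′,6′-dihydroxy-4′-methoxyacetophenone; 2 prenyl bromide
Product: 3 2′,6′-dihydroxy-4′-methoxy-3′-prenylacetophenone
Conditions: 2 (1.1 equiv), 10% aq KOH (2 equiv), 0 °C → rt, 3 h; then 1 M HCl
Reagents that add atoms: prenyl bromide (2), CC(C)=CCBr
Why: In water the potassium phenoxide of acylphloroglucinol 1 is alkylated on carbon by the allylic bromide (nuclear C-prenylation of an ambident phenoxide, a Friedel–Crafts-type SN2 alkylation), and because C3 and C5 of 1 are equivalent only one mono-C-prenyl isomer can form; no stereocentre is created.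

**Step 2**
Reactants: 3 2′,6′-dihydroxy-4′-methoxy-3′-prenylacetophenone; 4 4-hydroxybenzaldehyde
Product: 6 (E)-2′,6′,4-trihydroxy-4′-methoxy-3′-prenylchalcone, via aldol adduct 5 (not isolated)
Conditions: 4 (1.5 equiv), 50% aq KOH (12 equiv), EtOH, Ar, 0 °C → rt, 48 h; then poured into ice-cold 2 M HCl (pH 3), rapid extraction, crystallisation
Reagents that add atoms: 4-hydroxybenzaldehyde (4), O=Cc1ccc(O)cc1
Why: Claisen–Schmidt condensation (crossed aldol addition, then E1cB dehydration of adduct 5) with a non-enolisable aldehyde gives the thermodynamic E-enone, and in concentrated alkali the product is held as the ring-open chalcone polyphenoxide, so fast cold acidification delivers 6 before it can close to racemic flavanone; the carbinol centre of 5 is lost on dehydration.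

**Step 3**
Reactants: 6 (E)-2′,6′,4-trihydroxy-4′-methoxy-3′-prenylchalcone
Product: 8 target, via flavanone enol 7 (not isolated)
Conditions: N-[3,5-bis(trifluoromethyl)phenyl]-N′-(9-deoxy-epi-quinin-9-yl or 9-deoxy-epi-quinidin-9-yl)thiourea (10 mol%, whichever pseudoenantiomer delivers the 2S flavanone), PhMe/CH2Cl2 1:1, 0.05 M, −20 °C, 48–72 h; then silica plug (hexane/EtOAc, 0.5% AcOH), chromatography
Reagents that add atoms: none
Why: Proposed new method: a bifunctional cinchona amine–thiourea acts as a small-molecule chalcone isomerase, in which the quinuclidine deprotonates the unhindered 6′-OH (the 2′-OH next to the prenyl group stays locked in its buttressed chelate to C=O and is screened), the thiourea binds the enone carbonyl like the enzyme's oxyanion hole, and the ion-paired phenoxide adds 6-endo to the Si face of Cβ to give enol 7, which the quinuclidinium protonates to the 2S ketone; the closest known reaction type is the cinchona-base/thiourea-catalysed intramolecular oxa-Michael cyclisation of 2′-hydroxychalcones and alkylidene β-ketoesters to flavanones, and the preference for the 6-prenyl isomer parallels the uncatalysed closure of desmethylxanthohumol mainly to 6-prenylnaringenin.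

**Compound list**
1 | 1-(2,6-dihydroxy-4-methoxyphenyl)ethanone (2′,6′-dihydroxy-4′-methoxyacetophenone) | CC(=O)c1c(O)cc(OC)cc1O | starting material
2 | 1-bromo-3-methylbut-2-ene (prenyl bromide) | CC(C)=CCBr | starting material
3 | 1-[2,6-dihydroxy-4-methoxy-3-(3-methylbut-2-en-1-yl)phenyl]ethanone | CC(=O)c1c(O)cc(OC)c(CC=C(C)C)c1O | intermediate
4 | 4-hydroxybenzaldehyde | O=Cc1ccc(O)cc1 | starting material
5 | 1-[2,6-dihydroxy-4-methoxy-3-(3-methylbut-2-en-1-yl)phenyl]-3-hydroxy-3-(4-hydroxyphenyl)propan-1-one (racemic aldol adduct, not isolated) | COc1cc(O)c(C(=O)CC(O)c2ccc(O)cc2)c(O)c1CC=C(C)C | intermediate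
6 | (E)-1-[2,6-dihydroxy-4-methoxy-3-(3-methylbut-2-en-1-yl)phenyl]-3-(4-hydroxyphenyl)prop-2-en-1-one | COc1cc(O)c(C(=O)/C=C/c2ccc(O)cc2)c(O)c1CC=C(C)C | intermediate
7 | (2S)-2-(4-hydroxyphenyl)-7-methoxy-6-(3-methylbut-2-en-1-yl)-2H-chromene-4,5-diol (flavanone enol, not isolated) | COc1cc2c(c(O)c1CC=C(C)C)C(O)=C[C@@H](c1ccc(O)cc1)O2 | intermediate
8 | (2S)-5-hydroxy-2-(4-hydroxyphenyl)-7-methoxy-6-(3-methylbut-2-en-1-yl)-2,3-dihydro-4H-chromen-4-one | COc1cc2c(c(O)c1CC=C(C)C)C(=O)C[C@@H](c1ccc(O)cc1)O2 | target

**Total step count:** 3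
**Longest linear sequence:** 3 (1 → 3 → 6 → 8)

**Steps most likely to fail, with fallbacks**

Step 3 (highest risk). Three things can go wrong:
- Site selectivity: closure through the 2′-OH next to the prenyl group gives the 8-prenyl isomer. It is separable by chromatography and can be reopened to 6 in cold concentrated KOH and recycled.
- Enantioselectivity: 6′-hydroxychalcones also close without catalyst, and the product can reopen if the amine is left in, which would erode ee.
- Facial sense: the sense of induction of the catalyst on this substrate, which decides the pseudoenantiomer to use, is not known. It is checked on the first run by chiral HPLC and ECD (2S flavanones show a positive Cotton effect near 330 nm and a negative one near 290 nm).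

Fallback, setting out from 1 and coming back at 8: one of the two equivalent hydroxyls of 1 is alkylated with 3-chloro-3-methylbut-1-yne (K2CO3, KI, CuI cat., acetone, reflux) to 1-[2-hydroxy-4-methoxy-6-(2-methylbut-3-yn-2-yloxy)phenyl]ethanone F1. Lindlar semi-hydrogenation (H2, quinoline, EtOAc) gives 1-[2-hydroxy-4-methoxy-6-(2-methylbut-3-en-2-yloxy)phenyl]ethanone F2. Claisen–Schmidt condensation with 4 (KOH, EtOH, rt) gives (E)-1-[2-hydroxy-4-methoxy-6-(2-methylbut-3-en-2-yloxy)phenyl]-3-(4-hydroxyphenyl)prop-2-en-1-one F3. F3 has only one free ortho hydroxyl and no self-activating 6′-OH, so the same organocatalytic oxa-Michael (thiourea pseudoenantiomer as required) can close only one way, to (2S)-2-(4-hydroxyphenyl)-7-methoxy-5-(2-methylbut-3-en-2-yloxy)chroman-4-one F4. Heating F4 (PhMe, 110 °C, neutral) triggers an aromatic Claisen rearrangement that can go only to C6, since the other ortho position C4a is blocked; the allylic transposition turns the 1,1-dimethylallyl ether into the C6 prenyl group and frees the 5-OH, giving 8. The ee is polished by preparative chiral HPLC if needed.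

Step 2. The condensation runs on a substrate carrying three phenoxides, so conversion may be low, and the 2′,6′-dihydroxychalcone can close to racemic flavanone during work-up. Fallback, setting out from 3 and 4 and coming back at 6: 3 is protected with MOMCl/NaH (DMF, 0 °C) as 1-[4-methoxy-2,6-bis(methoxymethoxy)-3-(3-methylbut-2-en-1-yl)phenyl]ethanone F5, and 4 in the same way as 4-(methoxymethoxy)benzaldehyde F6. Their Claisen–Schmidt condensation (KOH, EtOH, rt) proceeds without phenoxide deactivation to (E)-1-[4-methoxy-2,6-bis(methoxymethoxy)-3-(3-methylbut-2-en-1-yl)phenyl]-3-[4-(methoxymethoxy)phenyl]prop-2-en-1-one F7. Mild acid removal of the three MOM groups (HCl, MeOH, rt) releases 6 under conditions where ring closure is slow.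

Step 1. O-alkylation, double prenylation and chroman formation can cut the yield of the C-prenyl product. Fallback, setting out from 1 and coming back at 3: O-prenylation of 1 with 2 (K2CO3, acetone, reflux; after the first alkylation the remaining hydroxyl is chelated and inert) gives 1-[2-hydroxy-4-methoxy-6-(3-methylbut-2-en-1-yloxy)phenyl]ethanone F8. An acid-clay O→C prenyl shift (montmorillonite K10, CH2Cl2, 0 °C → rt) then gives 3. This is regioconvergent: the ortho 1,3-shift and the para migration lead to the same compound, because the two free ring positions become equivalent once the phenol is released.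

**Further compounds**
F1 | step 3 | 1-[2-hydroxy-4-methoxy-6-(2-methylbut-3-yn-2-yloxy)phenyl]ethanone | CC(=O)c1c(O)cc(OC)cc1OC(C)(C)C#C
F2 | step 3 | 1-[2-hydroxy-4-methoxy-6-(2-methylbut-3-en-2-yloxy)phenyl]ethanone | CC(=O)c1c(O)cc(OC)cc1OC(C)(C)C=C
F3 | step 3 | (E)-1-[2-hydroxy-4-methoxy-6-(2-methylbut-3-en-2-yloxy)phenyl]-3-(4-hydroxyphenyl)prop-2-en-1-one | COc1cc(O)c(C(=O)/C=C/c2ccc(O)cc2)c(OC(C)(C)C=C)c1
F4 | step 3 | (2S)-2-(4-hydroxyphenyl)-7-methoxy-5-(2-methylbut-3-en-2-yloxy)chroman-4-one | COc1cc2c(c(OC(C)(C)C=C)c1)C(=O)C[C@@H](c1ccc(O)cc1)O2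
F5 | step 2 | 1-[4-methoxy-2,6-bis(methoxymethoxy)-3-(3-methylbut-2-en-1-yl)phenyl]ethanone | CC(=O)c1c(OCOC)cc(OC)c(CC=C(C)C)c1OCOC
F6 | step 2 | 4-(methoxymethoxy)benzaldehyde | COCOc1ccc(C=O)cc1
F7 | step 2 | (E)-1-[4-methoxy-2,6-bis(methoxymethoxy)-3-(3-methylbut-2-en-1-yl)phenyl]-3-[4-(methoxymethoxy)phenyl]prop-2-en-1-one | COCOc1ccc(/C=C/C(=O)c2c(OCOC)cc(OC)c(CC=C(C)C)c2OCOC)cc1
F8 | step 1 | 1-[2-hydroxy-4-methoxy-6-(3-methylbut-2-en-1-yloxy)phenyl]ethanone | CC(=O)c1c(O)cc(OC)cc1OCC=C(C)C
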